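(All constants belong to no real substance, and the outcome is calculated.)

Substrate still left in a flask is what intermediate can turn into side product, so this reckoning follows that leftover.

    substrate + intermediate → side product (k1 = 0.162 M⁻¹ s⁻¹)
    substrate → intermediate (k2 = 0.0843 s⁻¹)
    partner ⇌ dormant form (K3 = 2.45, k3 = 0.0546 s⁻¹)
    partner + intermediate → target (k4 = 5.22 M⁻¹ s⁻¹)

| setting | eta | gamma | theta | delta |
|---|---|---|---|---|
| substrate | 0.14 M | 0.14 M | 0.14 M (fed, over 1.0 min) | 0.14 M |
| partner | 0.168 M | 0.168 M (fed, over 1.0 min) | 0.168 M | 0.168 M (fed, over 6.0 s) |
| time | 80 s | 80 s | 80 s | 80 s |
| remark | everything together at the start | all else is in the flask from the start; the feed brings no volume worth counting | all else is in the flask from the start; the feed brings no volume worth counting | all else is in the flask from the start; the feed brings no volume worth counting |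

* the flask that comes out highest in amount of side product, in percent of the substrate charged, or "all alike" when all lie within 1.5 percentage points (eta / gamma / theta / delta / all alike)
* side product at the end, in percent of the substrate charged, eta
* side product at the end, in percent of the substrate charged, gamma
* side product at the end, in percent of the substrate charged, theta
* side product at the end, in percent of the substrate charged, delta

- in percentages every species weighs as the substrate in it: one side product counts as two
- run time (eta): 80 s

By the first-order step alone, the fraction of substrate left decays with a lifetime of 11.9 s. If nothing removed intermediate, it would hold the part already gone. Integrating fraction left times fraction gone, and counting each side product twice, gives the overlap ceiling, the side-step constant times the substrate charge over the first-order constant: 26.9%. The side step also uses substrate, but even at full charge its rate constant term stays below the first-order one, so the ceiling stands as a first figure.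

In gamma, partner arrives at 0.002800 M s⁻¹, slower than the initial 0.01180 M s⁻¹ of intermediate formation, so intermediate accumulates and the fed partner subtracts from it. The same integral removes 12.8%, leaving 14.1%. Fed partner might go dormant instead, but with a quarter of the charge as intermediate, it meets intermediate 3.35 times faster.

In eta, intermediate's half-life against charged partner is 0.790 s, shorter than the substrate lifetime, so while partner stands near its charge intermediate can be reckoned in a steady state, and the share is 2.59%. Yet partner's forward half-life towards the dormant form, 12.7 s, is comparable, and weighting by that decay multiplies the share by 1.48, giving 3.82%. Partner spent on target is still uncounted, so this figure is low, and the steady state holds early in eta and not late: with the substrate charge taken off the partner charge and the rest shared with the dormant form by 2.45, free partner stands near 0.008116 M, against which intermediate's half-life is 16.4 s, longer than the substrate lifetime, so late in eta intermediate outlasts substrate. Delta's feed of 6.0 s is shorter than the substrate lifetime, so it is reckoned like eta: 3.82%.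

In theta, substrate stands near feed rate times lifetime, 0.0277 M, while partner relaxes towards its dormant form in 9.02 s, well inside the feed. With half the substrate charge already spent on partner, free partner is about 0.0284 M, and the split of intermediate gives 6.05%. The highest is therefore gamma.

The forecast also named gamma, holding that “slow partner feed (gamma) lets intermediate pile up while substrate is still high”, but its figures differ from those above: 6.3% for eta, 12% for gamma, 4.6% for theta and 6% for delta.

The simulation gives gamma as highest, with 5.14% in eta, 14.7% in gamma, 4.92% in theta and 5.51% in delta. Gamma's dosing time is 5.1 times the lifetime of substrate against everything charged, and at 40.0 s gamma holds 2.52% substrate, 21.2% intermediate and 14.6% side product, ending 12 percentage points below the 26.9% ceiling. For the neighbour of gamma charged with 0.042 M of partner, the ceiling less its feed term gives 23.7%, and that flask holds 18.7% side product, with 52.7% still intermediate at 80.0 s.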